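## The problem

- Target 14 is a 2,3-dihydro-1-benzofuran (ring atoms O1, C2, C3, C3a, C7a). C2 (R) carries a 3-oxoprop-1-en-2-yl group and C3 (S) a 3-methylbutanoate, trans to each other. C5, para to O1, carries an (S)-1-acetoxyethyl group.
- The heterocycle must be made with the C2/C3 pair trans and in one absolute sense. The C3–O bond is its weak point: C3 is benzylic and ortho-linked to O1, so ionisation epimerises it or expels isovaleric acid to give the aromatic benzofuran.
- C1′ lies four bonds from C3 across the arene. It cannot control the ring stereocentres or be controlled by them, so it needs its own reagent-controlled step. As a para-alkoxybenzylic acetate it also ionises under acid.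
- Two different esters sit on two secondary benzylic oxygens and cannot be told apart by hydrolysis. Each acyl group must be delivered once, to the right oxygen.
- The α-substituted acrolein is a Michael acceptor whose allylic carbon is the O1-bearing C2, so addition–elimination would open the ring. It does not survive hydride and must be made last.
- The enabling feature: the exocyclic carbon on C2 carries two one-carbon arms (=CH2 and CHO), a gem-dimethyl carbon in disguise, and C3 carries oxygen. That exocyclic carbon, C2, C3, C3a, C7a and O1 are therefore the six ring atoms of a 2,2-dimethylchroman-3,4-diol in which O1 has slipped from the CMe2 carbon to its neighbour. The parent 2,2-dimethyl-2H-chromene is the best substrate class for catalytic asymmetric epoxidation of cis-alkenes.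

## Retrosynthesis

**14 ⇒ 13 ⇒ 12.** The aldehyde C=O and the allylic C–O are cut back to the C–H bonds of an isopropenyl methyl. The alternative, α-methylenation of a C2–CH2–CHO aldehyde, would pass through a β-aryloxy aldehyde that opens by retro-oxa-Michael reaction. Any oxidised side chain carried earlier would also clash with the hydride step. The forward allylic oxidation of 12 must take a methyl hydrogen and not the C2–H.

**12 ⇒ 11 ⇒ 10.** The acetate C–O and the C1′–H bond are cut to the aryl methyl ketone 10. Making C1′ earlier would drag a para-alkoxybenzylic ester through the epoxide opening and the cationic step. Kept as acetyl, the group para to O1 instead tempers ionisation at both benzylic carbons. The forward step is a catalyst-controlled ketone reduction that spares the alkene and the ester.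

**10 ⇒ 7 (via 9 and 8).** The O1–C2 bond of the dihydrofuran is cut and O1 is reconnected to the exocyclic carbon, with water added across. This gives the trans-chroman-3,4-diol monoester 7. The neighbouring cuts (C2–C3 by ylide or aldol chemistry, O1–C2 to an open-chain epoxide) would leave two stereocentres to be set in an acyclic setting and a free C3 alcohol to acylate afterwards. Here both stereocentres descend from one cis-alkene in a ring and the isovalerate is already in place. The forward reaction needs a 1,2-shift of O1 with inversion at chroman C3 (through triflate 8 and oxiranium ion 9), ahead of the ester carbonyl and the aryl bond, ending in loss of a methyl proton.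

**7 ⇒ 5 + 6.** The C4–O ester bond is cut to epoxide 5 and 3-methylbutanoic acid 6. Opening with water and acylating later would need regioselective acylation of a diol. Direct opening by the acid puts the ester on O4 and leaves the hydroxyl on C3 in one step. The forward reaction must be an SN2 opening at C4 with inversion.

**5 ⇒ 4.** Both epoxide C–O bonds are cut to chromene 4. The catalyst must select the alkene face; the substrate class is the textbook case.

**4 ⇒ 3 ⇒ 1 + 2.** The C4–C4a bond and the aryl O–C bond of the pyran are cut to propargyl ether 3, and 3 to phenol 1 and chloride 2. Direct condensation of an acceptor-substituted phenol with an enal is poor; the propargyl Claisen cascade is reliable for exactly such phenols.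

## Roads not taken

**Alternative 1:** (the most obvious) Cut O1–C2 back to a prenylated phenol, 1-[4-hydroxy-3-(3-methylbut-2-en-1-yl)phenyl]ethanone A1. Asymmetric epoxidation of the prenyl alkene, 5-exo-tet closure by the phenol and dehydration would give the tremetone-type ketone A2. This sets C2 well but leaves C3 bare. The C3 oxygen would then need a late benzylic C–H oxygenation, trans to the isopropenyl group, in competition with allylic C–H bonds and the ketone α-position. The hardest stereocentre is left to the least controllable reaction. The chosen plan brings the C3 oxygen in from the alkene with C2.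

**Alternative 2:** Cut the C3–H bond to the racemic 2-isopropenylbenzofuran-3(2H)-one A3. Asymmetric transfer hydrogenation with dynamic kinetic resolution would funnel both enantiomers to the cis-alcohol A4, and a Mitsunobu reaction with 6 would invert C3. Three structural problems follow:
- A3 is a β,γ-unsaturated ketone that should slip to the conjugated 2-isopropylidene isomer, which cannot racemise.
- The same hydride reduces the 5-acetyl group, so A4 has two benzylic carbinols that need different acyl groups, one with inversion and one with retention.
- Mitsunobu activation of a carbinol ortho-linked to O1 invites ionisation and aromatisation.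

The chosen plan never has a free C3 alcohol beside a free C1′ alcohol.

**Alternative 3:** Cut C2–C3 and O1–C2 together: a 2-methylallyl sulfonium ylide with 5-acetyl-2-hydroxybenzaldehyde A5 gives a vinyl epoxide that the phenoxide opens to the trans-alcohol A6. The difficulties:
- Absolute control needs a stoichiometric chiral sulfide.
- The ylide can also attack the acetyl ketone.
- The vinyl epoxide can open at its far alkene terminus to a seven-membered ether.
- A6 still needs acylation at the labile C3 alcohol.

The chosen plan takes its absolute configuration from a catalytic step and carries the ester through the ring-forming step.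

Key step: step 5

Remark on the chemistry: the sense of induction in step 3 is taken from the established behaviour of 2,2-dimethylchromenes, for which the (R,R)-configured manganese salen catalyst is expected to give the (3R,4R)-oxide; all later descriptors follow from it.

## Route

Step 1
Reactants: 1 4′-hydroxyacetophenone; 2 3-chloro-3-methylbut-1-yne
Product: 3 1-[4-(2-methylbut-3-yn-2-yloxy)phenyl]ethanone
Conditions: DBU, CuCl2·2H2O (cat.), MeCN, 0 °C to rt
Reagents that add atoms: 3-chloro-3-methylbut-1-yne (2), C#CC(C)(C)Cl
Why: Copper-catalysed O-propargylation of a phenol with a tertiary propargylic chloride is the standard entry to aryl 1,1-dimethylpropargyl ethers; the acetyl group is inert and no stereocentre is formed.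

Step 2
Reactants: 3 1-[4-(2-methylbut-3-yn-2-yloxy)phenyl]ethanone
Product: 4 1-(2,2-dimethyl-2H-chromen-6-yl)ethanone
Conditions: N,N-diethylaniline, 190 °C
Reagents that add atoms: none
Why: Aromatic propargyl Claisen rearrangement, tautomerisation, 1,5-hydrogen shift and oxa-6π electrocyclisation give the 2,2-dimethylchromene; the two ortho positions are equivalent and para-acceptor aryl ethers are standard substrates.

Step 3
Reactants: 4 1-(2,2-dimethyl-2H-chromen-6-yl)ethanone
Product: 5 (3R,4R)-6-acetyl-3,4-epoxy-2,2-dimethylchromane
Conditions: (R,R)-(salen)MnCl [salen = N,N′-bis(3,5-di-tert-butylsalicylidene)cyclohexane-1,2-diamine dianion] (5 mol %), mCPBA, N-methylmorpholine N-oxide, CH2Cl2, −78 °C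
Reagents that add atoms: 3-chloroperbenzoic acid, OOC(=O)c1cccc(Cl)c1
Why: Jacobsen–Katsuki epoxidation of a 2,2-dimethylchromene, its best substrate class; the catalyst alone sets C3 and C4 (both R), and the low-temperature peracid protocol avoids hypochlorite at the methyl ketone while Baeyer–Villiger oxidation should be negligible at −78 °C.

Step 4
Reactants: 5 (3R,4R)-6-acetyl-3,4-epoxy-2,2-dimethylchromane; 6 3-methylbutanoic acid
Product: 7 (3R,4S)-6-acetyl-3-hydroxy-2,2-dimethyl-3,4-dihydro-2H-chromen-4-yl 3-methylbutanoate
Conditions: 6 (4 equiv), Et3N (1 equiv), MeCN, 60 °C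
Reagents that add atoms: 3-methylbutanoic acid (6), CC(C)CC(=O)O
Why: Carboxylate opening of an epoxide by SN2 attack at the benzylic C4 (C3 is shielded by the gem-dimethyl group) inverts C4 and should give the trans hydroxy ester; the acetyl group para to O1 disfavours ionisation at C4, and the isovalerate arrives at its final oxygen without a protecting group.

Step 5
Reactants: 7 (3R,4S)-6-acetyl-3-hydroxy-2,2-dimethyl-3,4-dihydro-2H-chromen-4-yl 3-methylbutanoate
Product: 10 (2R,3S)-5-acetyl-2-(prop-1-en-2-yl)-2,3-dihydro-1-benzofuran-3-yl 3-methylbutanoate, via chromanyl triflate 8 (not isolated), via bridged oxiranium ion 9 (not isolated)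
Conditions: Tf2O (1.1 equiv), 2,6-di-tert-butyl-4-methylpyridine (3 equiv), CH2Cl2, −78 °C to rt
Reagents that add atoms: none
Why: Triflation of the C3 hydroxyl gives 8, whose equatorial C3–O bond lies antiperiplanar to the C2–O1 ring bond in the diequatorial half-chair of the trans isomer; O1 displaces triflate from the rear (3-exo-tet closure of the oxirane ring of 9), and the O1–CMe2 bond of 9 then breaks towards the tertiary carbon while the hindered pyridine removes a methyl proton, so the five-membered ring of 10 is not closed by a new bond but is what remains when the six-membered ring gives up its CMe2 carbon to the side chain. The closest known reaction type is the ring contraction of 2,2-dimethylchroman-3-ols to 2-(2-substituted propan-2-yl)-2,3-dihydrobenzofurans on activation of the hydroxyl by aminosulfur trifluorides or as sulfonates, a 1,2-shift of the aryl ether oxygen of the Wagner–Meerwein family. The new stereocentre C2 of 10 is the old C3: it is set by inversion in the intramolecular displacement and so is dictated by the configuration from step 3 (3R in 7 becomes 2R in 10, trans to the untouched C3 ester, 3S). Three selectivities are needed. O1 must migrate ahead of the aryl C4–C4a bond, the other bond antiperiplanar to the leaving group: only the oxygen shift leaves a tertiary cation, whereas the aryl shift would leave an acyloxy-substituted one. O1 must also outrun the ester carbonyl as neighbouring group: in the diequatorial conformer that oxygen is gauche to the C3–O bond and cannot reach its rear side, and neither conformer offers an antiperiplanar hydrogen for plain elimination. Finally a methyl hydrogen must be lost and not the ring hydrogen at the new C2: only methyl C–H bonds can align anti to the breaking O1–C bond of 9, and the bulky base at low temperature favours the six exposed methyl hydrogens, which avoids the enol ether that would aromatise with loss of isovaleric acid.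

Step 6
Reactants: 10 (2R,3S)-5-acetyl-2-(prop-1-en-2-yl)-2,3-dihydro-1-benzofuran-3-yl 3-methylbutanoate
Product: 11 (2R,3S)-5-[(1S)-1-hydroxyethyl]-2-(prop-1-en-2-yl)-2,3-dihydro-1-benzofuran-3-yl 3-methylbutanoate
Conditions: RuCl(p-cymene)[(S,S)-TsDPEN] (1 mol %), HCO2H/Et3N (5:2), CH2Cl2, 30 °C
Reagents that add atoms: none
Why: Noyori–Ikariya asymmetric transfer hydrogenation of an aryl methyl ketone; the (S,S)-diamine complex of divalent ruthenium should deliver hydride to the face that gives the (S)-carbinol, under pure catalyst control since the ring stereocentres are remote, and the alkene and ester are not touched by this metal–ligand bifunctional hydride.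

Step 7
Reactants: 11 (2R,3S)-5-[(1S)-1-hydroxyethyl]-2-(prop-1-en-2-yl)-2,3-dihydro-1-benzofuran-3-yl 3-methylbutanoate
Product: 12 (2R,3S)-5-[(1S)-1-acetoxyethyl]-2-(prop-1-en-2-yl)-2,3-dihydro-1-benzofuran-3-yl 3-methylbutanoate
Conditions: Ac2O, pyridine, DMAP (cat.), CH2Cl2, 0 °C
Reagents that add atoms: acetic anhydride, CC(=O)OC(C)=O
Why: DMAP-catalysed acetylation of the only free hydroxyl proceeds with retention at C1′; the basic medium keeps the para-alkoxybenzylic C–O bond from ionising.

Step 8
Reactants: 12 (2R,3S)-5-[(1S)-1-acetoxyethyl]-2-(prop-1-en-2-yl)-2,3-dihydro-1-benzofuran-3-yl 3-methylbutanoate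
Product: 13 (2R,3S)-5-[(1S)-1-acetoxyethyl]-2-(3-hydroxyprop-1-en-2-yl)-2,3-dihydro-1-benzofuran-3-yl 3-methylbutanoate
Conditions: SeO2 (0.3 equiv), t-BuOOH (3 equiv, in decane), CH2Cl2, rt
Reagents that add atoms: tert-butyl hydroperoxide, CC(C)(C)OO (terminal oxygen source); selenium dioxide, O=[Se]=O (oxygen carrier)
Why: Riley allylic oxidation (ene reaction at the terminal CH2, then 2,3-sigmatropic shift) should take a methyl hydrogen, because the C2 methine C–H lies near the alkene plane and is deactivated by O1 and the C3 ester; the room-temperature catalytic variant spares both esters.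

Step 9
Reactants: 13 (2R,3S)-5-[(1S)-1-acetoxyethyl]-2-(3-hydroxyprop-1-en-2-yl)-2,3-dihydro-1-benzofuran-3-yl 3-methylbutanoate
Product: 14 (2R,3S)-5-[(1S)-1-acetoxyethyl]-2-(3-oxoprop-1-en-2-yl)-2,3-dihydro-1-benzofuran-3-yl 3-methylbutanoate
Conditions: activated MnO2, CH2Cl2, rt
Reagents that add atoms: none
Why: MnO2 oxidation of a primary allylic alcohol to the enal is neutral and heterogeneous, with no base or nucleophile that could add to the acrolein and expel O1; any enal already formed in step 8 converges on the same product.

## Compound list

1 | 4′-hydroxyacetophenone | CC(=O)c1ccc(O)cc1 | starting material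
2 | 3-chloro-3-methylbut-1-yne | C#CC(C)(C)Cl | starting material
3 | 1-[4-(2-methylbut-3-yn-2-yloxy)phenyl]ethanone | CC(=O)c1ccc(OC(C)(C)C#C)cc1 | intermediate
4 | 1-(2,2-dimethyl-2H-chromen-6-yl)ethanone | CC(=O)c1ccc2OC(C)(C)C=Cc2c1 | intermediate
5 | (3R,4R)-6-acetyl-3,4-epoxy-2,2-dimethylchromane | CC1(C)Oc2ccc(C(C)=O)cc2[C@H]3O[C@@H]13 | intermediate
6 | 3-methylbutanoic acid | CC(C)CC(=O)O | starting material
7 | (3R,4S)-6-acetyl-3-hydroxy-2,2-dimethyl-3,4-dihydro-2H-chromen-4-yl 3-methylbutanoate | CC1(C)Oc2ccc(C(C)=O)cc2[C@H](OC(=O)CC(C)C)[C@H]1O | intermediate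
8 | (3R,4S)-6-acetyl-2,2-dimethyl-3-(trifluoromethylsulfonyloxy)-3,4-dihydro-2H-chromen-4-yl 3-methylbutanoate | CC1(C)Oc2ccc(C(C)=O)cc2[C@H](OC(=O)CC(C)C)[C@H]1OS(=O)(=O)C(F)(F)F | intermediate
9 | O-aryl oxiranium ion in which O1 bridges the CMe2 carbon and the inverted old C3, with the C4 ester unchanged | CC1(C)[O+]2c3ccc(C(C)=O)cc3[C@H](OC(=O)CC(C)C)[C@@H]12 | intermediate
10 | (2R,3S)-5-acetyl-2-(prop-1-en-2-yl)-2,3-dihydro-1-benzofuran-3-yl 3-methylbutanoate | C=C(C)[C@H]1Oc2ccc(C(C)=O)cc2[C@@H]1OC(=O)CC(C)C | intermediate
11 | (2R,3S)-5-[(1S)-1-hydroxyethyl]-2-(prop-1-en-2-yl)-2,3-dihydro-1-benzofuran-3-yl 3-methylbutanoate | C=C(C)[C@H]1Oc2ccc([C@H](C)O)cc2[C@@H]1OC(=O)CC(C)C | intermediate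
12 | (2R,3S)-5-[(1S)-1-acetoxyethyl]-2-(prop-1-en-2-yl)-2,3-dihydro-1-benzofuran-3-yl 3-methylbutanoate | C=C(C)[C@H]1Oc2ccc([C@H](C)OC(C)=O)cc2[C@@H]1OC(=O)CC(C)C | intermediate
13 | (2R,3S)-5-[(1S)-1-acetoxyethyl]-2-(3-hydroxyprop-1-en-2-yl)-2,3-dihydro-1-benzofuran-3-yl 3-methylbutanoate | C=C(CO)[C@H]1Oc2ccc([C@H](C)OC(C)=O)cc2[C@@H]1OC(=O)CC(C)C | intermediate
14 | (2R,3S)-5-[(1S)-1-acetoxyethyl]-2-(3-oxoprop-1-en-2-yl)-2,3-dihydro-1-benzofuran-3-yl 3-methylbutanoate | C=C(C=O)[C@H]1Oc2ccc([C@H](C)OC(C)=O)cc2[C@@H]1OC(=O)CC(C)C | target

## Step count and least certain steps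

Total step count: 9. Longest linear sequence: 9 (the route is fully linear from 1).

**Step 5 (key step).** Two processes are most likely to go wrong. The C4 ester carbonyl may take part from the minor diaxial conformer, which would keep the six-membered ring. Alternatively an open tertiary cation may lose the ring hydrogen instead of a methyl hydrogen, which leads to aromatisation with loss of the acid. Enol triflate formation at the acetyl group by excess anhydride is a minor risk.

The fallback separates migration from alkene formation. It sets out from 7, which is converted with MsCl/Et3N to the mesylate (3R,4S)-6-acetyl-2,2-dimethyl-3-(methylsulfonyloxy)-3,4-dihydro-2H-chromen-4-yl 3-methylbutanoate F1. Buffered solvolysis of F1 (2,6-lutidine, aqueous hexafluoropropan-2-ol, 50 °C) lets water capture the rearranged cation and should give the tertiary carbinol (2S,3S)-5-acetyl-2-(2-hydroxypropan-2-yl)-2,3-dihydro-1-benzofuran-3-yl 3-methylbutanoate F2. The change of descriptor at C2 is due only to ligand priority. An E2-type dehydration (SOCl2/pyridine at 0 °C, or the Burgess reagent), the classical way from such carbinols to isopropenyl groups, returns to the route at 10.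

**Step 4.** Partial ionisation at C4 would erode the trans specificity, and the acyl group could shift to O3 in the warm buffered medium. The fallback sets out from 5. Opening with hydroxide (NaOH, aqueous dioxane, 60 °C), a strong nucleophile that attacks C4 by SN2, gives the trans-diol 1-[(3R,4S)-3,4-dihydroxy-2,2-dimethyl-3,4-dihydro-2H-chromen-6-yl]ethanone F3. Its benzylic 4-hydroxyl is then acylated selectively (3-methylbutanoic anhydride, Et3N, DMAP cat., CH2Cl2, −40 °C) beside the 3-hydroxyl, which is flanked by the gem-dimethyl carbon. The fallback comes back at 7.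

**Step 8.** The ene step may abstract the C2 methine hydrogen and so destroy the ring. The selenium acids may also promote loss of isovaleric acid or ionisation of the benzylic acetate. The fallback sets out from 12. An electrophilic ene-type chlorination (Ca(OCl)2, solid CO2, CH2Cl2/H2O, 0 °C) gives the allylic chloride (2R,3S)-5-[(1S)-1-acetoxyethyl]-2-(3-chloroprop-1-en-2-yl)-2,3-dihydro-1-benzofuran-3-yl 3-methylbutanoate F4. Oxygen transfer from trimethylamine N-oxide in DMSO at rt (displacement at the primary allylic carbon, then elimination) comes back to the route at 14 without passing through 13.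

**Step 6.** The ketone is electron-rich (para to O1), so hydride transfer is slow and partly reversible. This may leave the reduction incomplete or erode the selectivity at C1′. The fallback sets out from 10. NaBH4 in MeOH at −20 °C should give 11 together with its C1′ epimer (2R,3S)-5-[(1R)-1-hydroxyethyl]-2-(prop-1-en-2-yl)-2,3-dihydro-1-benzofuran-3-yl 3-methylbutanoate F5. Immobilised Candida antarctica lipase B with vinyl acetate acylates 1-arylethanols of the (R) series, so F5 becomes the acetate (2R,3S)-5-[(1R)-1-acetoxyethyl]-2-(prop-1-en-2-yl)-2,3-dihydro-1-benzofuran-3-yl 3-methylbutanoate F6. The untouched (S)-alcohol is separated by chromatography, and the fallback comes back at 11.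

## Further compounds

F1 | step 5 | (3R,4S)-6-acetyl-2,2-dimethyl-3-(methylsulfonyloxy)-3,4-dihydro-2H-chromen-4-yl 3-methylbutanoate | CC1(C)Oc2ccc(C(C)=O)cc2[C@H](OC(=O)CC(C)C)[C@H]1OS(C)(=O)=O
F2 | step 5 | (2S,3S)-5-acetyl-2-(2-hydroxypropan-2-yl)-2,3-dihydro-1-benzofuran-3-yl 3-methylbutanoate | CC(C)(O)[C@H]1Oc2ccc(C(C)=O)cc2[C@@H]1OC(=O)CC(C)C
F3 | step 4 | 1-[(3R,4S)-3,4-dihydroxy-2,2-dimethyl-3,4-dihydro-2H-chromen-6-yl]ethanone | CC1(C)Oc2ccc(C(C)=O)cc2[C@H](O)[C@H]1O
F4 | step 8 | (2R,3S)-5-[(1S)-1-acetoxyethyl]-2-(3-chloroprop-1-en-2-yl)-2,3-dihydro-1-benzofuran-3-yl 3-methylbutanoate | C=C(CCl)[C@H]1Oc2ccc([C@H](C)OC(C)=O)cc2[C@@H]1OC(=O)CC(C)C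
F5 | step 6 | (2R,3S)-5-[(1R)-1-hydroxyethyl]-2-(prop-1-en-2-yl)-2,3-dihydro-1-benzofuran-3-yl 3-methylbutanoate | C=C(C)[C@H]1Oc2ccc([C@@H](C)O)cc2[C@@H]1OC(=O)CC(C)C
F6 | step 6 | (2R,3S)-5-[(1R)-1-acetoxyethyl]-2-(prop-1-en-2-yl)-2,3-dihydro-1-benzofuran-3-yl 3-methylbutanoate | C=C(C)[C@H]1Oc2ccc([C@@H](C)OC(C)=O)cc2[C@@H]1OC(=O)CC(C)C
A1 | alternative 1 | 1-[4-hydroxy-3-(3-methylbut-2-en-1-yl)phenyl]ethanone | CC(=O)c1ccc(O)c(CC=C(C)C)c1
A2 | alternative 1 | 1-[(2S)-2-(prop-1-en-2-yl)-2,3-dihydro-1-benzofuran-5-yl]ethanone | C=C(C)[C@H]1Oc2ccc(C(C)=O)cc2C1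
A3 | alternative 2 | 5-acetyl-2-(prop-1-en-2-yl)-1-benzofuran-3(2H)-one (racemic) | C=C(C)C1Oc2ccc(C(C)=O)cc2C1=O
A4 | alternative 2 | (2R,3R)-5-[(1S)-1-hydroxyethyl]-2-(prop-1-en-2-yl)-2,3-dihydro-1-benzofuran-3-ol | C=C(C)[C@H]1Oc2ccc([C@H](C)O)cc2[C@H]1O
A5 | alternative 3 | 5-acetyl-2-hydroxybenzaldehyde | CC(=O)c1ccc(O)c(C=O)c1
A6 | alternative 3 | 1-[(2R,3S)-3-hydroxy-2-(prop-1-en-2-yl)-2,3-dihydro-1-benzofuran-5-yl]ethanone | C=C(C)[C@H]1Oc2ccc(C(C)=O)cc2[C@@H]1O
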